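**Retrosynthetic overview**
- Target ⇐ global hydrogenolysis of a tetra-O-benzyl precursor that already carries both stereocentres.
- Dihydrofuran ring (formed last): the O1–C2 bond is made by a catalytic enantioselective cycloisomerisation of a 2-hydroxystilbene through a p-quinone methide; this one C–O bond formation closes the ring and fixes the trans-(2R,3S) pair.
- Stilbene ⇐ Suzuki–Miyaura coupling of a 2'-bromoflavonol with a (Z)-alkenylboronate made from 4-iodo-2-methoxyphenol and benzyl propargyl ether (Sonogashira, then copper-catalysed borylation).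
- Flavonol ring C (pyranone, formed first; rings A and B are bought as arenes) ⇐ Algar–Flynn–Oyamada oxidative cyclisation of the chalcone from 4-(benzyloxy)-2-bromo-3-hydroxybenzaldehyde and 2-hydroxy-4,6-bis(benzyloxy)acetophenone.

Assumption: the sense of induction of the new ring-closing step cannot be predicted with certainty; both catalyst antipodes are commercial, and the step uses the one that gives the (2R,3S) product.

**Step 1**
Reactants: 1 4-iodo-2-methoxyphenol; 2 benzyl prop-2-yn-1-yl ether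
Product: 3 4-[3-(benzyloxy)prop-1-yn-1-yl]-2-methoxyphenol
Conditions: PdCl2(PPh3)2 (2 mol %), CuI (4 mol %), Et3N, THF, rt to 40 °C
Reagents that add atoms: none
Why: Sonogashira coupling of an aryl iodide with a terminal alkyne tolerates the free phenol and the benzyl ether; no stereocentre is formed.

**Step 2**
Reactants: 3 4-[3-(benzyloxy)prop-1-yn-1-yl]-2-methoxyphenol
Product: 4 4-[(Z)-3-(benzyloxy)-2-(4,4,5,5-tetramethyl-1,3,2-dioxaborolan-2-yl)prop-1-en-1-yl]-2-methoxyphenol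
Conditions: CuCl (5 mol %), Xantphos (5 mol %), NaOtBu (10 mol %), B2pin2 (1.2 equiv), MeOH (2 equiv), THF, rt
Reagents that add atoms: bis(pinacolato)diboron, CC1(C)OB(OC1(C)C)B1OC(C)(C)C(C)(C)O1
Why: Copper-catalysed formal hydroboration (protoboration): syn borylcupration puts copper on the aryl-bearing carbon and boron on the carbon distal to the arene, and methanolysis of the C–Cu bond gives the (Z)-alkenylboronate; the propargylic ether is the one factor that could erode this regiochemistry.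

**Step 3**
Reactants: 5 4-(benzyloxy)-3-hydroxybenzaldehyde
Product: 6 4-(benzyloxy)-2-bromo-3-hydroxybenzaldehyde
Conditions: Br2 (1.05 equiv), NaOAc, Fe powder (cat.), AcOH, rt
Reagents that add atoms: bromine, BrBr
Why: Electrophilic aromatic bromination ortho to the free phenol, which for isovanillin-type 3-hydroxy-4-alkoxybenzaldehydes under NaOAc/Fe buffering goes to C2 between OH and CHO.

**Step 4**
Reactants: 6 4-(benzyloxy)-2-bromo-3-hydroxybenzaldehyde; 7 1-[2,4-bis(benzyloxy)-6-hydroxyphenyl]ethan-1-one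
Product: 8 (E)-1-[2,4-bis(benzyloxy)-6-hydroxyphenyl]-3-[4-(benzyloxy)-2-bromo-3-hydroxyphenyl]prop-2-en-1-one
Conditions: KOH (50% aq, 10 equiv), EtOH, rt, 48 h; then HCl to pH 4
Reagents that add atoms: none
Why: Claisen–Schmidt (crossed aldol) condensation; the phenoxide of 6 is meta to the formyl group and does not deactivate it, and the E-enone forms under thermodynamic control.

**Step 5**
Reactants: 8 (E)-1-[2,4-bis(benzyloxy)-6-hydroxyphenyl]-3-[4-(benzyloxy)-2-bromo-3-hydroxyphenyl]prop-2-en-1-one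
Product: 10 5,7-bis(benzyloxy)-2-[4-(benzyloxy)-2-bromo-3-hydroxyphenyl]-3-hydroxy-4H-chromen-4-one, via dihydroflavonol 9 (not isolated)
Conditions: NaOH (2 M aq), H2O2 (30% aq), MeOH/THF, 0 °C to rt; then HCl
Reagents that add atoms: hydrogen peroxide, OO
Why: Algar–Flynn–Oyamada reaction: conjugate addition of the 2'-phenoxide closes the pyranone ring (O1–C2 bond), hydrogen peroxide hydroxylates the flavanone enolate to dihydroflavonol 9, and further oxidation aromatises it; low temperature favours the six-membered closure over aurone formation, the known risk with a 6'-alkoxy group.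

**Step 6**
Reactants: 10 5,7-bis(benzyloxy)-2-[4-(benzyloxy)-2-bromo-3-hydroxyphenyl]-3-hydroxy-4H-chromen-4-one; 4 4-[(Z)-3-(benzyloxy)-2-(4,4,5,5-tetramethyl-1,3,2-dioxaborolan-2-yl)prop-1-en-1-yl]-2-methoxyphenol
Product: 11 5,7-bis(benzyloxy)-2-{4-(benzyloxy)-2-[(Z)-3-(benzyloxy)-1-(4-hydroxy-3-methoxyphenyl)prop-1-en-2-yl]-3-hydroxyphenyl}-3-hydroxy-4H-chromen-4-one
Conditions: Pd(OAc)2 (5 mol %), SPhos (10 mol %), K3PO4 (4 equiv), dioxane/H2O (5:1), 90 °C; NH4Cl work-up, Et3N-washed silica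
Reagents that add atoms: none
Why: Suzuki–Miyaura coupling with retention of alkene geometry; SPhos is the standard ligand for di-ortho-substituted aryl bromides and hindered alkenylboronates, excess K3PO4 covers the free phenols, and the acid-free work-up prevents racemic ring closure.

**Step 7**
Reactants: 11 5,7-bis(benzyloxy)-2-{4-(benzyloxy)-2-[(Z)-3-(benzyloxy)-1-(4-hydroxy-3-methoxyphenyl)prop-1-en-2-yl]-3-hydroxyphenyl}-3-hydroxy-4H-chromen-4-one
Product: 13 5,7-bis(benzyloxy)-2-[(2R,3S)-7-(benzyloxy)-3-[(benzyloxy)methyl]-2-(4-hydroxy-3-methoxyphenyl)-2,3-dihydro-1-benzofuran-4-yl]-3-hydroxy-4H-chromen-4-one, via p-quinone methide 12 (not isolated)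
Conditions: TRIP [3,3'-bis(2,4,6-triisopropylphenyl)-1,1'-binaphthyl-2,2'-diyl hydrogen phosphate] (10 mol %; the single enantiomer that gives (2R,3S)-13), PhMe/CH2Cl2 (4:1), 5 Å MS, 0 °C, 0.02 M
Reagents that add atoms: none
Why: Proposed new method: chiral phosphoric acid-catalysed enantioselective cycloisomerisation (formal 5-endo hydroalkoxylation) of a 2-hydroxystilbene, in which the phosphate is hydrogen-bonded to the ring B phenol next to the alkene and protonates the adjacent alkene carbon (future C3) to give the phosphate-bound 4-hydroxybenzylic cation, i.e. p-quinone methide 12; C-protonation is reversible, so the two C3 epimers of 12 interconvert through 11 (dynamic kinetic asymmetric transformation) and the catalyst-bound phenol closes 5-exo on the methide carbon of the matched epimer anti to CH2OBn, forming O1–C2 and setting trans-(2R,3S); the closest known reactions are chiral phosphoric acid-catalysed 1,6-additions to p-quinone methides generated in situ, confined-acid asymmetric hydroalkoxylation of alkenes, and the racemic acid-mediated quinone methide ring closure to phenylcoumarans.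

**Step 8**
Reactants: 13 5,7-bis(benzyloxy)-2-[(2R,3S)-7-(benzyloxy)-3-[(benzyloxy)methyl]-2-(4-hydroxy-3-methoxyphenyl)-2,3-dihydro-1-benzofuran-4-yl]-3-hydroxy-4H-chromen-4-one
Product: 14 3,5,7-trihydroxy-2-[(2R,3S)-7-hydroxy-2-(4-hydroxy-3-methoxyphenyl)-3-(hydroxymethyl)-2,3-dihydro-1-benzofuran-4-yl]-4H-chromen-4-one
Conditions: H2 (1 atm), Pd/C (10 wt %), THF/MeOH (1:1), rt, monitored to completion
Reagents that add atoms: none
Why: Hydrogenolysis of four benzyl ethers at 1 atm and room temperature; the flavonol double bond and the cyclic secondary benzylic aryl ether of a trans-phenylcoumaran are known to survive these mild conditions, so both stereocentres are untouched.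

**Compound list**
1 | 4-iodo-2-methoxyphenol | COc1cc(I)ccc1O | starting material
2 | benzyl prop-2-yn-1-yl ether | C#CCOCc1ccccc1 | starting material
3 | 4-[3-(benzyloxy)prop-1-yn-1-yl]-2-methoxyphenol | COc1cc(C#CCOCc2ccccc2)ccc1O | intermediate
4 | 4-[(Z)-3-(benzyloxy)-2-(4,4,5,5-tetramethyl-1,3,2-dioxaborolan-2-yl)prop-1-en-1-yl]-2-methoxyphenol | COc1cc(/C=C(\COCc2ccccc2)B2OC(C)(C)C(C)(C)O2)ccc1O | intermediate
5 | 4-(benzyloxy)-3-hydroxybenzaldehyde | O=Cc1ccc(OCc2ccccc2)c(O)c1 | starting material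
6 | 4-(benzyloxy)-2-bromo-3-hydroxybenzaldehyde | O=Cc1ccc(OCc2ccccc2)c(O)c1Br | intermediate
7 | 1-[2,4-bis(benzyloxy)-6-hydroxyphenyl]ethan-1-one | CC(=O)c1c(O)cc(OCc2ccccc2)cc1OCc1ccccc1 | starting material
8 | (E)-1-[2,4-bis(benzyloxy)-6-hydroxyphenyl]-3-[4-(benzyloxy)-2-bromo-3-hydroxyphenyl]prop-2-en-1-one | O=C(/C=C/c1ccc(OCc2ccccc2)c(O)c1Br)c1c(O)cc(OCc2ccccc2)cc1OCc1ccccc1 | intermediate
9 | trans-5,7-bis(benzyloxy)-2-[4-(benzyloxy)-2-bromo-3-hydroxyphenyl]-3-hydroxy-2,3-dihydro-4H-chromen-4-one (racemic; one enantiomer drawn) | O=C1c2c(OCc3ccccc3)cc(OCc3ccccc3)cc2O[C@H](c2ccc(OCc3ccccc3)c(O)c2Br)[C@H]1O | intermediate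
10 | 5,7-bis(benzyloxy)-2-[4-(benzyloxy)-2-bromo-3-hydroxyphenyl]-3-hydroxy-4H-chromen-4-one | O=c1c(O)c(-c2ccc(OCc3ccccc3)c(O)c2Br)oc2cc(OCc3ccccc3)cc(OCc3ccccc3)c12 | intermediate
11 | 5,7-bis(benzyloxy)-2-{4-(benzyloxy)-2-[(Z)-3-(benzyloxy)-1-(4-hydroxy-3-methoxyphenyl)prop-1-en-2-yl]-3-hydroxyphenyl}-3-hydroxy-4H-chromen-4-one | COc1cc(/C=C(\COCc2ccccc2)c2c(O)c(OCc3ccccc3)ccc2-c2oc3cc(OCc4ccccc4)cc(OCc4ccccc4)c3c(=O)c2O)ccc1O | intermediate
12 | 5,7-bis(benzyloxy)-2-{4-(benzyloxy)-2-[(2S)-1-(benzyloxy)-3-(3-methoxy-4-oxocyclohexa-2,5-dien-1-ylidene)propan-2-yl]-3-hydroxyphenyl}-3-hydroxy-4H-chromen-4-one (p-quinone methide; exocyclic alkene geometry not defined) | COC1=CC(=C[C@H](COCc2ccccc2)c2c(O)c(OCc3ccccc3)ccc2-c2oc3cc(OCc4ccccc4)cc(OCc4ccccc4)c3c(=O)c2O)C=CC1=O | intermediate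
13 | 5,7-bis(benzyloxy)-2-[(2R,3S)-7-(benzyloxy)-3-[(benzyloxy)methyl]-2-(4-hydroxy-3-methoxyphenyl)-2,3-dihydro-1-benzofuran-4-yl]-3-hydroxy-4H-chromen-4-one | COc1cc([C@@H]2Oc3c(OCc4ccccc4)ccc(-c4oc5cc(OCc6ccccc6)cc(OCc6ccccc6)c5c(=O)c4O)c3[C@H]2COCc2ccccc2)ccc1O | intermediate
14 | 3,5,7-trihydroxy-2-[(2R,3S)-7-hydroxy-2-(4-hydroxy-3-methoxyphenyl)-3-(hydroxymethyl)-2,3-dihydro-1-benzofuran-4-yl]-4H-chromen-4-one | COc1cc([C@@H]2Oc3c(O)ccc(-c4oc5cc(O)cc(O)c5c(=O)c4O)c3[C@H]2CO)ccc1O | target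

**Totals**
Total step count: 8. Longest linear sequence: 6 steps (5 → 6 → 8 → 10 → 11 → 13 → 14, steps 3 to 8).

**Three steps most likely to fail**

Step 7 (the proposed new ring closure). It may be slow, give low enantioselectivity, or lose material to acid-promoted side reactions of the allylic ether. The fallback sets out from 11 and comes back at 13, and uses only known chemistry. The alkene of 11 is hydrogenated enantioselectively with [Ir(cod)((R)-tBu-PHOX)]BArF (2 mol %), H2 (50 bar), CH2Cl2, rt. This is established reactivity for trisubstituted stilbene-type alkenes and leaves benzyl ethers and the flavonol alone. It gives 5,7-bis(benzyloxy)-2-{4-(benzyloxy)-2-[(2S)-1-(benzyloxy)-3-(4-hydroxy-3-methoxyphenyl)propan-2-yl]-3-hydroxyphenyl}-3-hydroxy-4H-chromen-4-one F1, in which C3 is already fixed. DDQ (1.1 equiv, CH2Cl2, 0 °C) then oxidises the 4-hydroxybenzylic CH2 to quinone methide 12, and the neighbouring phenol traps it trans to the C3 substituent, giving 13.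

Step 6 (Suzuki coupling on a bromide flanked by the flavonol and a phenol). It may stall or lose the boronate by protodeboronation. The fallback sets out from 6 (with 4) and comes back at 11, moving the coupling to the less hindered aldehyde stage. Aldehyde 6 and boronate 4 are coupled under Pd(OAc)2/SPhos, K3PO4, dioxane/H2O, 70 °C to give 4-(benzyloxy)-2-[(Z)-3-(benzyloxy)-1-(4-hydroxy-3-methoxyphenyl)prop-1-en-2-yl]-3-hydroxybenzaldehyde F2. Claisen–Schmidt condensation of this with 7 (KOH, EtOH, rt) gives (E)-1-[2,4-bis(benzyloxy)-6-hydroxyphenyl]-3-{4-(benzyloxy)-2-[(Z)-3-(benzyloxy)-1-(4-hydroxy-3-methoxyphenyl)prop-1-en-2-yl]-3-hydroxyphenyl}prop-2-en-1-one F3. Algar–Flynn–Oyamada oxidation (NaOH, H2O2, MeOH/THF, 0 °C) then passes through racemic trans-5,7-bis(benzyloxy)-2-{4-(benzyloxy)-2-[(Z)-3-(benzyloxy)-1-(4-hydroxy-3-methoxyphenyl)prop-1-en-2-yl]-3-hydroxyphenyl}-3-hydroxy-2,3-dihydro-4H-chromen-4-one F4, which is not isolated, and gives 11.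

Step 5 (Algar–Flynn–Oyamada reaction with a 6'-benzyloxy group and an ortho-bromo ring). It may divert to the aurone. The fallback sets out from 7 (with 6) and comes back at 10, using the stepwise epoxide route to dihydroflavonols. Ketone 7 is protected (MOMCl, iPr2NEt, CH2Cl2) as 1-[2,4-bis(benzyloxy)-6-(methoxymethoxy)phenyl]ethan-1-one F5. Claisen–Schmidt condensation with 6 (KOH, EtOH) gives (E)-1-[2,4-bis(benzyloxy)-6-(methoxymethoxy)phenyl]-3-[4-(benzyloxy)-2-bromo-3-hydroxyphenyl]prop-2-en-1-one F6. Nucleophilic epoxidation (H2O2, NaOH, MeOH/THF) cannot give an aurone because the phenol is blocked, and gives racemic trans-[2,4-bis(benzyloxy)-6-(methoxymethoxy)phenyl]{3-[4-(benzyloxy)-2-bromo-3-hydroxyphenyl]oxiran-2-yl}methanone F7. HCl in MeOH (55 °C) removes the methoxymethyl group, and the freed phenol opens the epoxide at the benzylic carbon to give dihydroflavonol 9, isolated here. I2/KOAc in AcOH (100 °C) dehydrogenates 9 to 10.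

**Further compounds**
F1 | step 7 | 5,7-bis(benzyloxy)-2-{4-(benzyloxy)-2-[(2S)-1-(benzyloxy)-3-(4-hydroxy-3-methoxyphenyl)propan-2-yl]-3-hydroxyphenyl}-3-hydroxy-4H-chromen-4-one | COc1cc(C[C@H](COCc2ccccc2)c2c(O)c(OCc3ccccc3)ccc2-c2oc3cc(OCc4ccccc4)cc(OCc4ccccc4)c3c(=O)c2O)ccc1O
F2 | step 6 | 4-(benzyloxy)-2-[(Z)-3-(benzyloxy)-1-(4-hydroxy-3-methoxyphenyl)prop-1-en-2-yl]-3-hydroxybenzaldehyde | COc1cc(/C=C(\COCc2ccccc2)c2c(O)c(OCc3ccccc3)ccc2C=O)ccc1O
F3 | step 6 | (E)-1-[2,4-bis(benzyloxy)-6-hydroxyphenyl]-3-{4-(benzyloxy)-2-[(Z)-3-(benzyloxy)-1-(4-hydroxy-3-methoxyphenyl)prop-1-en-2-yl]-3-hydroxyphenyl}prop-2-en-1-one | COc1cc(/C=C(\COCc2ccccc2)c2c(O)c(OCc3ccccc3)ccc2/C=C/C(=O)c2c(O)cc(OCc3ccccc3)cc2OCc2ccccc2)ccc1O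
F4 | step 6 | trans-5,7-bis(benzyloxy)-2-{4-(benzyloxy)-2-[(Z)-3-(benzyloxy)-1-(4-hydroxy-3-methoxyphenyl)prop-1-en-2-yl]-3-hydroxyphenyl}-3-hydroxy-2,3-dihydro-4H-chromen-4-one (racemic; one enantiomer drawn) | COc1cc(/C=C(\COCc2ccccc2)c2c(O)c(OCc3ccccc3)ccc2[C@H]5Oc3cc(OCc4ccccc4)cc(OCc4ccccc4)c3C(=O)[C@@H]5O)ccc1O
F5 | step 5 | 1-[2,4-bis(benzyloxy)-6-(methoxymethoxy)phenyl]ethan-1-one | CC(=O)c1c(OCOC)cc(OCc2ccccc2)cc1OCc1ccccc1
F6 | step 5 | (E)-1-[2,4-bis(benzyloxy)-6-(methoxymethoxy)phenyl]-3-[4-(benzyloxy)-2-bromo-3-hydroxyphenyl]prop-2-en-1-one | O=C(/C=C/c1ccc(OCc2ccccc2)c(O)c1Br)c1c(OCOC)cc(OCc2ccccc2)cc1OCc1ccccc1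
F7 | step 5 | trans-[2,4-bis(benzyloxy)-6-(methoxymethoxy)phenyl]{3-[4-(benzyloxy)-2-bromo-3-hydroxyphenyl]oxiran-2-yl}methanone (racemic; one enantiomer drawn) | O=C([C@H]1O[C@@H]1c1ccc(OCc2ccccc2)c(O)c1Br)c1c(OCOC)cc(OCc2ccccc2)cc1OCc1ccccc1
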